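(Readings and results are calculated from invented constants.)

| flask | starting material | free catalyst | temperature | remark | time |
|---|---|---|---|---|---|
| east | 0.16 M | 21 mM | 116 °C | run made earlier |  |
| south-west | 0.64 M | 21 mM | 130 °C | run made earlier |  |
| dawn | 0.32 M | 21 mM | 110 °C |  | 15 h |
| noon | 0.32 M | 21 mM | 135 °C |  | 15 h |

- east (time / h: catalyst intermediate / %, starting material / %, target / %): 0.833: 2, 96, 4; 2.50: 3, 86, 8; 4.00: 6, 80, 15; 6.00: 5, 73, 21; 10.0: 4, 62, 28; 12.0: 4, 60, 29; 15.0: 5, 57, 33
- south-west (time / h: catalyst intermediate / %, starting material / %, target / %): 0.500: 3, 92, 5; 0.667: 2, 93, 4; 1.00: 2, 87, 10; 1.33: 1, 88, 11; 2.00: 1, 82, 13; 4.00: 1, 78, 18; 6.00: 1, 72, 19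

(each reading ± 1.5 percentage points)

1. which of these there is most of at the end, counted by the starting material in it, dawn (target / starting material / catalyst intermediate)
2. which of these there is most of at the end, counted by the starting material in it, noon (target / starting material / catalyst intermediate)
3. final amount of the leader among these, as a percentage of the starting material charged, in dawn
4. final amount of the leader among these, as a percentage of the starting material charged, in noon

- the numbers in the tables scatter by 1.5 percentage points (one standard deviation)

I begin with an easy count: target in molar units over catalyst charged is the turnover number N, how many targets the average catalyst molecule has delivered. The south-west run climbs ever more slowly, from 10% target at 1.00 h to 18% at 4.00 h and 19% at 6.00 h, and its reading at 4.00 h gives N = 5.49. I call this N_s, the slowing number, the turnovers per catalyst charged that the south-west run reads once its climb has slowed. The objection is that N_s is a mark on a slowing curve and no ceiling, and the east run shows 2.51 at its last reading, less than N_s, so a flask needs time to come near it.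

So I need the pace. Taken as first order, the early readings give 0.0558 h⁻¹ in the east run and 0.139 h⁻¹ in the south-west run. Turnovers then run in proportion to the charge and to this temperature factor. On this scaling noon matches N_s at about 5.77 h, sooner than its end, so I take noon's end to lie near N_s, though the scaling assumes that the slowing stretches with the pace, which I cannot test. Its target is then 36.0%. If each catalyst holds at most one starting material, which is 6.56% of the charge, noon keeps about 57.4% starting material, more than target. One doubt stays: noon is hotter than the south-west run, and two runs cannot show whether N_s moves with temperature.

Dawn I scale from the east run and get N = 3.40, below N_s, so dawn is still climbing. Its target is 22.3%, leaving about 71.1% starting material, more than target.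

The forecast, noting that “Both runs then stall well beyond simple depletion”, names starting material for dawn at 74% (67% to 81%) and starting material for noon at 55% (44% to 66%).

The flasks give starting material in dawn at 72.1%, with target 23.0%, and starting material in noon at 56.3%, with target 37.4%.

    starting material + free catalyst → catalyst intermediate (k = 0.0370 M⁻¹ min⁻¹, Ea = 93.0 kJ mol⁻¹)
    catalyst intermediate ⇌ free catalyst + target (K = 0.0450 M, k = 1.30 min⁻¹, Ea = 102 kJ mol⁻¹, ΔH = −9.00 kJ mol⁻¹)
    2 catalyst intermediate → spent catalyst (k = 0.0530 M⁻¹ min⁻¹, Ea = 99.0 kJ mol⁻¹)
    (constants at 110 °C)

Noon stands at N = 4.85 at 7.50 h and N = 5.69 at its end, so it passes N_s of 5.49 later than my 5.77 h. At 120 °C, the neighbour of noon, the same reckoning matches N_s at about 15.4 h, close to its end at 15 h, so target should stand near 36.0%. That flask holds 30.2% target, which is N = 4.60, and 64.0% starting material, with spent catalyst at 61.2% of the catalyst charged and free catalyst at 11.7%.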